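Assumption: side-chain locants are primed (C1' is the ring-bound CH2), and nerol (≥97 % Z), geranyl acetate (≥98 % E), D-(−)-diethyl tartrate and 4-methoxy-2-methylphenol are used as bought. The route is a paper design and has not been run.

**Retrosynthetic overview**
1. The quinone is unveiled last by oxidising a prenylated quinol monomethyl ether (quinol → quinone, as in the biosynthesis). It is the only ring of the target; the benzene ring of the phenol is carried through and no carbocycle is built.
2. The aryl–C1' bond comes from a biomimetic, protecting-group-free ortho-prenylation of 4-methoxy-2-methylphenol with the complete C20 allylic alcohol that already carries the (10'S,11'S)-diol.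
3. The C20 triol comes from a C8'–C9' union of a trilithiated dihydroxy sulfone (C9'–C16') with (E,E)-8-bromogeranyl acetate (C1'–C8'), then desulfonylation and deacetylation.
4. The dihydroxy sulfone comes from Payne rearrangement–sulfinate opening of (2R,3S)-epoxynerol, made by Sharpless epoxidation of nerol. The epoxidation sets C11'; the Payne inversion sets C10'.
5. Ring order: oxirane (step 1), rearranged oxirane (step 2, opened at once), benzoquinone (step 8).

**Route**

Step 1
Reactants: 1 nerol [(2Z)-3,7-dimethylocta-2,6-dien-1-ol]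
Product: 2 (2R,3S)-2,3-epoxynerol {[(2R,3S)-3-methyl-3-(4-methylpent-3-en-1-yl)oxiran-2-yl]methanol}
Conditions: Ti(OiPr)4 (10 mol%), D-(−)-DET (12 mol%), t-BuOOH (2 equiv), 4 Å MS, CH2Cl2, −20 °C
Reagents that add atoms: tert-butyl hydroperoxide, CC(C)(C)OO
Why: Katsuki–Sharpless asymmetric epoxidation: only the allylic 2,3-alkene binds to the Ti–tartrate template, and D-(−)-DET delivers oxygen to the face that gives the (2R,3S) cis-epoxide (mirror image of the L-tartrate product, usually ≥90 % ee for nerol), which fixes the future C11' and presets C10' for one inversion.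

Step 2
Reactants: 2 (2R,3S)-2,3-epoxynerol
Product: 4 (2R,3S)-3,7-dimethyl-1-(phenylsulfonyl)oct-6-ene-2,3-diol, via Payne-rearranged terminal epoxide 3 (not isolated)
Conditions: PhSO2Na (4 equiv), 0.5 M aq NaOH, t-BuOH–H2O 1:1, 75 °C
Reagents that add atoms: sodium benzenesulfinate, [Na+].[O-]S(=O)c1ccccc1
Why: Proposed new method: under aqueous hydroxide the epoxy alkoxide equilibrates by Payne rearrangement (O1 attacks C2 in a 3-exo SN2 with clean inversion to give terminal epoxide 3) and the soft S-nucleophile PhSO2− opens the far more reactive monosubstituted oxirane at C1 (Curtin–Hammett), so C2 (future C10') is inverted exactly once and C3 (future C11') is untouched; the closest known reactions are the Payne rearrangement–thiolate opening of 2,3-epoxy alcohols and the opening of terminal epoxides by sodium sulfinates in hot water.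

Step 3
Reactants: 5 geranyl acetate [(2E)-3,7-dimethylocta-2,6-dien-1-yl acetate]
Product: 6 (2E,6E)-8-hydroxy-3,7-dimethylocta-2,6-dien-1-yl acetate
Conditions: SeO2 (0.3 equiv), t-BuOOH (3 equiv), salicylic acid (0.1 equiv), CH2Cl2, rt
Reagents that add atoms: tert-butyl hydroperoxide, CC(C)(C)OO (oxygen relayed through catalytic selenium dioxide, O=[Se]=O)
Why: Sharpless–Umbreit SeO2/t-BuOOH allylic oxidation (ene reaction then [2,3]-shift) attacks only the (E)-methyl of the electron-rich terminal alkene, because the 2,3-alkene is deactivated by the allylic acetate, and gives the (E)-allylic alcohol.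

Step 4
Reactants: 6 (2E,6E)-8-hydroxy-3,7-dimethylocta-2,6-dien-1-yl acetate
Product: 7 (2E,6E)-8-bromo-3,7-dimethylocta-2,6-dien-1-yl acetate
Conditions: CBr4 (1.2 equiv), PPh3 (1.25 equiv), CH2Cl2, 0 °C
Reagents that add atoms: carbon tetrabromide, BrC(Br)(Br)Br
Why: Appel reaction: neutral SN2 bromination of the primary allylic alcohol without allylic transposition or E/Z loss, and the acetate is untouched.

Step 5
Reactants: 4 (2R,3S)-3,7-dimethyl-1-(phenylsulfonyl)oct-6-ene-2,3-diol; 7 (2E,6E)-8-bromo-3,7-dimethylocta-2,6-dien-1-yl acetate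
Product: 9 (2E,6E,10R,11S)-10,11-dihydroxy-3,7,11,15-tetramethyl-9-(phenylsulfonyl)hexadeca-2,6,14-trien-1-yl acetate (C9 epimer mixture), via trilithio sulfone 8 (not isolated)
Conditions: n-BuLi (3.0 equiv), THF–DMPU 5:1, −78 → −30 °C; then 7 (1.05 equiv), −78 °C, 1 h; AcOH quench at −78 °C
Reagents that add atoms: none
Why: C-alkylation of a β-hydroxy sulfone polyanion (Julia-type sulfone alkylation): the O,O,C-trilithio species 8 cannot β-eliminate (oxide is no leaving group) and its carbanion displaces the primary allylic bromide by SN2 at −78 °C faster than it attacks the acetate, which forges C8'–C9' with both alkene geometries and both carbinol centres untouched (10R is the same spatial arrangement as 10S in the sulfur-free compounds, and the new sulfone-bearing centre is erased in step 6).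

Step 6
Reactants: 9 (2E,6E,10R,11S)-10,11-dihydroxy-3,7,11,15-tetramethyl-9-(phenylsulfonyl)hexadeca-2,6,14-trien-1-yl acetate
Product: 11 (2E,6E,10S,11S)-3,7,11,15-tetramethylhexadeca-2,6,14-triene-1,10,11-triol, via desulfonylated acetate 10 (not isolated)
Conditions: 6 % Na(Hg) (6 equiv Na), Na2HPO4 (6 equiv), MeOH–THF 3:1, −20 → 0 °C; then K2CO3 (1 equiv), MeOH, rt
Reagents that add atoms: none
Why: Reductive desulfonylation with buffered sodium amalgam (electron transfer, C–S cleavage, protonation by MeOH; with a free β-hydroxyl, protonation outruns Julia-type elimination, and the non-allylic position rules out alkene migration), followed in the same flask by K2CO3/MeOH transesterification of the acetate; no stereocentre is affected.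

Step 7
Reactants: 11 (2E,6E,10S,11S)-3,7,11,15-tetramethylhexadeca-2,6,14-triene-1,10,11-triol; 12 4-methoxy-2-methylphenol
Product: 13 2-[(2E,6E,10S,11S)-10,11-dihydroxy-3,7,11,15-tetramethylhexadeca-2,6,14-trien-1-yl]-4-methoxy-6-methylphenol
Conditions: acidic Al2O3 (Brockmann I, ca. 2 g per mmol of 11), 12 (3 equiv), ClCH2CH2Cl, reflux, 24 h; elution with EtOAc–MeOH
Reagents that add atoms: none
Why: Alumina-templated dehydrative ortho-allylation of a free phenol with a free allylic alcohol (Friedel–Crafts-type aromatic prenylation, the laboratory counterpart of the prenyl-transferase step): the phenol is held on the surface as an aluminium phenoxide, the primary allylic alcohol ionises there and is delivered to the only free ortho carbon (para is blocked by OMe, the other ortho by Me) with retention of the 2'E geometry, while the non-allylic sec/tert-diol and the isolated trisubstituted alkenes are not ionised at 83 °C.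

Step 8
Reactants: 13 2-[(2E,6E,10S,11S)-10,11-dihydroxy-3,7,11,15-tetramethylhexadeca-2,6,14-trien-1-yl]-4-methoxy-6-methylphenol
Product: 15 target quinone 2-[(2E,6E,10S,11S)-10,11-dihydroxy-3,7,11,15-tetramethylhexadeca-2,6,14-trien-1-yl]-6-methylcyclohexa-2,5-diene-1,4-dione, via quinol hemiketal 14 (not isolated)
Conditions: PhI(OAc)2 (1.1 equiv), MeCN–H2O 2:1, 0 °C, 15 min
Reagents that add atoms: water, O
Why: Hypervalent-iodine oxidative demethylation of a p-methoxyphenol (quinol-to-quinone oxidation as in the biosynthesis): ligand exchange at I(III), para attack of water to hemiketal 14 and loss of methanol give the quinone within minutes at 0 °C, far faster than glycol cleavage or alkene oxidation, so the (10'S,11'S)-diol is untouched.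

**Compound list**
1 | nerol, (2Z)-3,7-dimethylocta-2,6-dien-1-ol | CC(C)=CCC/C(C)=C\CO | starting material
2 | (2R,3S)-2,3-epoxynerol, [(2R,3S)-3-methyl-3-(4-methylpent-3-en-1-yl)oxiran-2-yl]methanol | OC[C@H]1O[C@@]1(C)CCC=C(C)C | intermediate
3 | (2S)-6-methyl-2-[(2S)-oxiran-2-yl]hept-5-en-2-ol (Payne isomer, formed in situ) | CC(C)=CCC[C@](C)(O)[C@@H]1CO1 | intermediate
4 | (2R,3S)-3,7-dimethyl-1-(phenylsulfonyl)oct-6-ene-2,3-diol | CC(C)=CCC[C@](C)(O)[C@@H](O)CS(=O)(=O)c1ccccc1 | intermediate
5 | geranyl acetate, (2E)-3,7-dimethylocta-2,6-dien-1-yl acetate | CC(C)=CCC/C(C)=C/COC(C)=O | starting material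
6 | (2E,6E)-8-hydroxy-3,7-dimethylocta-2,6-dien-1-yl acetate | OC/C(C)=C/CC/C(C)=C/COC(C)=O | intermediate
7 | (2E,6E)-8-bromo-3,7-dimethylocta-2,6-dien-1-yl acetate | BrC/C(C)=C/CC/C(C)=C/COC(C)=O | intermediate
8 | O,O,C-trilithio derivative of 4 (formed in situ) | CC(C)=CCC[C@](C)(O[Li])[C@@H](O[Li])C([Li])S(=O)(=O)c1ccccc1 | intermediate
9 | (2E,6E,10R,11S)-10,11-dihydroxy-3,7,11,15-tetramethyl-9-(phenylsulfonyl)hexadeca-2,6,14-trien-1-yl acetate (C9 epimers) | CC(C)=CCC[C@](C)(O)[C@@H](O)C(C/C(C)=C/CC/C(C)=C/COC(C)=O)S(=O)(=O)c1ccccc1 | intermediate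
10 | (2E,6E,10S,11S)-10,11-dihydroxy-3,7,11,15-tetramethylhexadeca-2,6,14-trien-1-yl acetate (formed in situ) | CC(C)=CCC[C@](C)(O)[C@@H](O)CC/C(C)=C/CC/C(C)=C/COC(C)=O | intermediate
11 | (2E,6E,10S,11S)-3,7,11,15-tetramethylhexadeca-2,6,14-triene-1,10,11-triol | CC(C)=CCC[C@](C)(O)[C@@H](O)CC/C(C)=C/CC/C(C)=C/CO | intermediate
12 | 4-methoxy-2-methylphenol | COc1ccc(O)c(C)c1 | starting material
13 | 2-[(2E,6E,10S,11S)-10,11-dihydroxy-3,7,11,15-tetramethylhexadeca-2,6,14-trien-1-yl]-4-methoxy-6-methylphenol | CC(C)=CCC[C@](C)(O)[C@@H](O)CC/C(C)=C/CC/C(C)=C/Cc1cc(OC)cc(C)c1O | intermediate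
14 | 2-[(2E,6E,10S,11S)-10,11-dihydroxy-3,7,11,15-tetramethylhexadeca-2,6,14-trien-1-yl]-4-hydroxy-4-methoxy-6-methylcyclohexa-2,5-dien-1-one (formed in situ, C4 epimers) | CC(C)=CCC[C@](C)(O)[C@@H](O)CC/C(C)=C/CC/C(C)=C/CC1=CC(O)(OC)C=C(C)C1=O | intermediate
15 | 2-[(2E,6E,10S,11S)-10,11-dihydroxy-3,7,11,15-tetramethylhexadeca-2,6,14-trien-1-yl]-6-methylcyclohexa-2,5-diene-1,4-dione | CC(C)=CCC[C@](C)(O)[C@@H](O)CC/C(C)=C/CC/C(C)=C/CC1=CC(=O)C=C(C)C1=O | target

**Step count**
Total: 8 steps. Longest linear sequence: 6 steps (1 → 2 → 5 → 6 → 7 → 8, or 3 → 4 → 5 → 6 → 7 → 8).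

**Steps most likely to fail, with fallbacks**

Step 2. Sulfinate may be too sluggish, so that hydroxide opening to the triol or base-induced erosion of the β-hydroxy sulfone competes. The fallback sets out from 2 and uses the classical Payne rearrangement–thiolate opening: PhSH (slow addition), 0.5 M NaOH, t-BuOH–H2O, reflux gives (2R,3S)-3,7-dimethyl-1-(phenylsulfanyl)oct-6-ene-2,3-diol F1. Chemoselective sulfur oxidation (30 % H2O2, cat. ammonium molybdate, EtOH, 0 °C → rt; the trisubstituted alkene is left alone) then returns to the route at 4.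

Step 5. The strongly basic carbanion of 8 may acylate on, or enolise, the acetate of 7 instead of displacing bromide. The fallback sets out from 7 and removes the ester before the union: DIBAL-H (2.2 equiv, CH2Cl2, −78 °C) gives (2E,6E)-8-bromo-3,7-dimethylocta-2,6-dien-1-ol F2. n-BuLi (1 equiv, THF, −78 °C) converts it into lithium (2E,6E)-8-bromo-3,7-dimethylocta-2,6-dien-1-olate F3, which is added at once to trilithio sulfone 8. The ester-free alkylation gives (2E,6E,10R,11S)-3,7,11,15-tetramethyl-9-(phenylsulfonyl)hexadeca-2,6,14-triene-1,10,11-triol F4. Na(Hg)/Na2HPO4/MeOH then leads straight back to the route at 11, bypassing 9 and 10.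

Step 7 (the riskiest). The free diol may block the alumina surface, or the allyl cation may scramble the 2'-alkene or close to a chroman. The fallback sets out from 11 and replaces the acid-surface prenylation by an anionic one:
- 2,2-Dimethoxypropane, PPTS, acetone gives (2E,6E)-3,7-dimethyl-9-[(4S,5S)-2,2,5-trimethyl-5-(4-methylpent-3-en-1-yl)-1,3-dioxolan-4-yl]nona-2,6-dien-1-ol F5.
- CBr4/PPh3 (CH2Cl2, 0 °C) gives (4S,5S)-4-[(3E,7E)-9-bromo-3,7-dimethylnona-3,7-dien-1-yl]-2,2,5-trimethyl-5-(4-methylpent-3-en-1-yl)-1,3-dioxolane F6.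
- Phenol 12 with NaH in toluene gives sodium 4-methoxy-2-methylphenolate F7. Its tight ion pair in the non-polar solvent is C-alkylated by F6 at the only free ortho position (Claisen-type ortho C-alkylation of a phenoxide), giving 2-{(2E,6E)-3,7-dimethyl-9-[(4S,5S)-2,2,5-trimethyl-5-(4-methylpent-3-en-1-yl)-1,3-dioxolan-4-yl]nona-2,6-dien-1-yl}-4-methoxy-6-methylphenol F8.
- 80 % aq AcOH at rt removes the acetonide and returns to the route at 13.

**Further compounds**
F1 | step 2 | (2R,3S)-3,7-dimethyl-1-(phenylsulfanyl)oct-6-ene-2,3-diol | CC(C)=CCC[C@](C)(O)[C@@H](O)CSc1ccccc1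
F2 | step 5 | (2E,6E)-8-bromo-3,7-dimethylocta-2,6-dien-1-ol | BrC/C(C)=C/CC/C(C)=C/CO
F3 | step 5 | lithium (2E,6E)-8-bromo-3,7-dimethylocta-2,6-dien-1-olate | BrC/C(C)=C/CC/C(C)=C/CO[Li]
F4 | step 5 | (2E,6E,10R,11S)-3,7,11,15-tetramethyl-9-(phenylsulfonyl)hexadeca-2,6,14-triene-1,10,11-triol (C9 epimers) | CC(C)=CCC[C@](C)(O)[C@@H](O)C(C/C(C)=C/CC/C(C)=C/CO)S(=O)(=O)c1ccccc1
F5 | step 7 | (2E,6E)-3,7-dimethyl-9-[(4S,5S)-2,2,5-trimethyl-5-(4-methylpent-3-en-1-yl)-1,3-dioxolan-4-yl]nona-2,6-dien-1-ol | CC(C)=CCC[C@]1(C)OC(C)(C)O[C@H]1CC/C(C)=C/CC/C(C)=C/CO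
F6 | step 7 | (4S,5S)-4-[(3E,7E)-9-bromo-3,7-dimethylnona-3,7-dien-1-yl]-2,2,5-trimethyl-5-(4-methylpent-3-en-1-yl)-1,3-dioxolane | CC(C)=CCC[C@]1(C)OC(C)(C)O[C@H]1CC/C(C)=C/CC/C(C)=C/CBr
F7 | step 7 | sodium 4-methoxy-2-methylphenolate | [Na+].[O-]c1ccc(OC)cc1C
F8 | step 7 | 2-{(2E,6E)-3,7-dimethyl-9-[(4S,5S)-2,2,5-trimethyl-5-(4-methylpent-3-en-1-yl)-1,3-dioxolan-4-yl]nona-2,6-dien-1-yl}-4-methoxy-6-methylphenol | CC(C)=CCC[C@]1(C)OC(C)(C)O[C@H]1CC/C(C)=C/CC/C(C)=C/Cc2cc(OC)cc(C)c2O
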